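Early readings lag, and then the curves close up. Green and red, charged with 0.37 M and 0.52 M of substrate, read 8% and 5% at 2.00 h, then 74% and 76% at 12.0 h. So I reckon in percent of the substrate charged.

| flask | substrate | coupling partner | remark | time |
|---|---|---|---|---|
| amber | 0.22 M | 0.525 M | run made earlier |  |
| green | 0.37 M | 0.525 M | run made earlier |  |
| red | 0.52 M | 0.525 M | run made earlier |  |
| blue | 0.50 M | 0.64 M | run made earlier |  |
| winter | 0.25 M | 0.400 M |  | 8.0 h |
| spring | 0.50 M | 0.525 M |  | 25 h |

- amber (time / h: product / %): 5.00: 33; 10.0: 72; 15.0: 85; 20.0: 94; 25.0: 99
- green (time / h: product / %): 2.00: 8; 6.00: 38; 12.0: 74; 20.0: 95; 25.0: 96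
- red (time / h: product / %): 2.00: 5; 6.00: 37; 12.0: 76; 20.0: 81; 25.0: 90
- blue (time / h: product / %): 2.00: 4; 4.00: 23; 8.00: 56; 12.0: 75; 25.0: 94

(standard deviation of a reading: 2 percentage points)

- product is meant together with its crystals
- solid, in amounts per volume of the solution: crystals
- what was read earlier has a scatter of 2 percentage points, one standard deviation
- on the list of suspects stand: substrate -> intermediate A; coupling partner + intermediate A -> intermediate B; intermediate B -> intermediate C; intermediate B -> intermediate D; intermediate C <-> intermediate E; intermediate D -> product; crystals <-> product

* which of the two ends with the higher amount of product, in percent of the substrate charged ("neither" if they lie within 2 percentage points) (winter / spring / neither)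
* product at the end, in percent of the substrate charged, winter
* product at the end, in percent of the substrate charged, spring

Winter stops early, so I need its point on the rising curve, and I have two ways to it. Blue, with a ratio of coupling partner to substrate of 1.28, reads 56% at 8.00 h. Green gives the second way. I treat its rise as pseudo-first-order. The unconverted part falls from 62.0% to 26.0% between 6.00 h and 12.0 h, so the constant is 0.145 /h. Run forward to 8.0 h, that gives 53.6%. These are different flasks, and they lie 2.4 percentage points apart, with a scatter of 2 points on each reading. So I take their mean as the through-share, the percent of the substrate charged that stands as product at 8.0 h with coupling partner in excess: 54.8%. Winter has a ratio of partner to substrate of 1.60, so this is my number for winter.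

For spring the two ways part. Green's constant, run to 25 h, gives 96.1%, but red reads 90% at 25.0 h. The constant cheats here. It comes from green, with a ratio of partner to substrate of 1.42, while red has 1.01 and spring 1.05. So I commit to red's reading for spring.

The forecast says 54% for winter, 91% for spring, and spring: “Spring clearly ends higher.” My numbers stand close to these but are not the same.

Winter ends at 52.5% and spring at 90.2%, so spring ends higher, and the forecast held.

    substrate → intermediate A (k = 0.910 /h)
    coupling partner + intermediate A → intermediate B (k = 1.30 /M/h)
    intermediate B → intermediate C (k = 0.140 /h)
    intermediate B → intermediate D (k = 3.90 /h)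
    intermediate C ⇌ intermediate E (K = 0.330, k = 1.30 /h)
    intermediate D → product (k = 0.220 /h)
    crystals ⇌ product, rate k7*(cs7 - [product]) while solid is left; crystals form when [product] > cs7 (solubility = 0.480 M, k = 3.50 /h)

The through-share stood 2.3 points above winter, which still holds 31.1% as intermediate D at 8.00 h. A neighbour of winter is charged with 0.10 M of coupling partner. Its substrate is down to 0.0689% at the end, and at one partner per substrate its partner charge covers 40.0% of the substrate charged. I reckon the through-share of that as 21.9%. That neighbour ends at 18.8%, with 17.7% of its coupling partner left and 67.0% standing as intermediate A.

(The data stem from a simulated flask for substances that don't exist, and the scatter is random.)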